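**Plan**

Numbering: non-hydrogen atoms of the target SMILES read left to right (C1–C27). Ring A = azepane (N21, C22–C27), ring B = pyrrole (C11, C12, C13, N21, C22), ring C = carbocycle (C3, C4, C10, C11, C22, C23), ring D = lactone (C4, O5, C6, C8, C10), ring E = side-chain lactone (C14, C15, C16, C18, O20).
Enabling feature: lactone D is cis-fused to ring C and its C8–C10 bond ends at C10, the carbon attached to pyrrole carbon C11. An acetate carbenoid hung on O5 of C4 therefore reaches the pyrrole-activated C10–H bond cis to O5 through a five-membered transition state.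
Cuts, in retrosynthetic order: C16=CH2 reduction; C14–C15 and O20–C18 (ring E from a C13 aldehyde); C8–C9; C8–C10 (carbenoid C–H insertion); C13–carboxyl; C10–C11 and C4–C10 (epoxide route to ring C); C3–C23; C22–C23 and N21–C27.
Forward order: ring A is closed on pyrrole B, the C3–C23 bond is made, ring C is closed, C13 is esterified and O5 diazoacetylated, ring D is closed, the C8 methyl is added, and ring E is built last.
Stereochemistry: C3 (and with it C23) from an enamine catalyst; C4 by Felkin–Anh addition to the C3-branched aldehyde; C10 relayed from C4 in the insertion; C8 by convex-face hydrogenation; C14 from a chiral chromium catalyst; C16 by hydrogenation anti to the pyrrolyl group.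

Key step: step 10

Assumption: the sense of induction of the imidazolidinone (Si face of the enamine carbon C3) and of the chromium ligand (Si face of the C13 aldehyde) is taken from their behaviour with simple aldehydes; if either proves opposite, the antipodal catalyst is used.

**Route**

Step 1
Reactants: 1 pyrrole; 2 ethyl 5-bromopentanoate
Product: 4 5-(1H-pyrrol-1-yl)pentanoic acid, via ethyl 5-(1H-pyrrol-1-yl)pentanoate 3 (not isolated)
Conditions: NaH, DMF, 0 °C to rt; then LiOH, H2O/THF, rt; HCl to pH 3
Reagents that add atoms: lithium hydroxide, [Li+].[OH-]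
Why: N-alkylation of sodium pyrrolide by the primary bromide (SN2 at nitrogen in DMF) followed by saponification of the ethyl ester in the same flask gives the acid.

Step 2
Reactants: 4 5-(1H-pyrrol-1-yl)pentanoic acid
Product: 5 5,6,7,8-tetrahydro-9H-pyrrolo[1,2-a]azepin-9-one
Conditions: PPA, 90 °C
Reagents that add atoms: none
Why: Intramolecular Friedel–Crafts acylation at the pyrrole α-carbon closes the seven-membered ring A, as is known for polyphosphoric acid cyclisations of pyrrole-tethered acids.

Step 3
Reactants: 5 5,6,7,8-tetrahydro-9H-pyrrolo[1,2-a]azepin-9-one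
Product: 6 racemic 6,7,8,9-tetrahydro-5H-pyrrolo[1,2-a]azepin-9-ol
Conditions: NaBH4, MeOH/THF, 0 °C to rt
Reagents that add atoms: none
Why: Borohydride reduction of the 2-acylpyrrole ketone gives the carbinol, whose configuration is irrelevant because C23 is ionised in the next step.

Step 4
Reactants: 6 racemic 6,7,8,9-tetrahydro-5H-pyrrolo[1,2-a]azepin-9-ol; 7 butanal
Product: 8 (2R)-2-[(9R)-6,7,8,9-tetrahydro-5H-pyrrolo[1,2-a]azepin-9-yl]butanal
Conditions: (2S,5S)-5-benzyl-2-tert-butyl-3-methylimidazolidin-4-one·TFA (20 mol %), butanal (3 equiv), Et2O, 0 °C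
Reagents that add atoms: none
Why: In this enamine-catalysed SN1-type α-alkylation of an aldehyde the acid co-catalyst ionises the pyrrolyl carbinol to a 1-azafulvenium ion, the E-enamine of butanal captures it on the face left open by the benzyl group so that C3 should be set as R, and C23 (R) follows from the relative orientation of the two prochiral partners in an open transition state, any C23 epimer being removed by chromatography.

Step 5
Reactants: 8 (2R)-2-[(9R)-6,7,8,9-tetrahydro-5H-pyrrolo[1,2-a]azepin-9-yl]butanal
Product: 9 (2S)-2-{(1R)-1-[(9R)-6,7,8,9-tetrahydro-5H-pyrrolo[1,2-a]azepin-9-yl]propyl}oxirane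
Conditions: Me3S+ I−, n-BuLi, THF, −10 °C; then 8, −78 to 0 °C
Reagents that add atoms: trimethylsulfonium iodide, C[S+](C)C.[I-]
Why: Corey–Chaykovsky epoxidation, in which dimethylsulfonium methylide adds irreversibly under Felkin–Anh control (anti to the bulky C23 substituent, past H3), should give the (4S)-epoxide, and the low temperature limits enolisation at C3.

Step 6
Reactants: 9 (2S)-2-{(1R)-1-[(9R)-6,7,8,9-tetrahydro-5H-pyrrolo[1,2-a]azepin-9-yl]propyl}oxirane
Product: 10 tricyclic alcohol (rings A to C; 3-ethyl, 4-hydroxy; 3R,4R,23R)
Conditions: InBr3 (10 mol %), CH2Cl2 (0.01 M), −20 to 0 °C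
Reagents that add atoms: none
Why: Lewis-acid-promoted intramolecular Friedel–Crafts alkylation of pyrrole β-carbon C11 by the terminal epoxide carbon C10 (6-endo opening at the unhindered CH2, preferred over a strained 5-exo closure) forms ring C without touching C4, so the hydroxyl ends trans to the C3 ethyl group.

Step 7
Reactants: 10 tricyclic alcohol
Product: 12 C13 benzyl ester alcohol, via bis(trichloroacetyl) compound 11 (not isolated)
Conditions: Cl3CCOCl (2.5 equiv), 2,6-lutidine, CH2Cl2, 0 °C to rt; then BnOH, NaH, THF, 0 °C to rt
Reagents that add atoms: trichloroacetyl chloride, O=C(Cl)C(Cl)(Cl)Cl; benzyl alcohol, OCc1ccccc1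
Why: Friedel–Crafts trichloroacetylation of the free pyrrole α-position C13 (with concurrent O-acylation at C4) followed by haloform-type alcoholysis with benzyloxide turns the trichloromethyl ketone into the benzyl ester and strips the labile O-trichloroacetate, which installs the electron-withdrawing group that shields the pyrrole in the carbenoid step.

Step 8
Reactants: 12 C13 benzyl ester alcohol
Product: 13 C4 bromoacetate
Conditions: BrCH2COBr, NaHCO3, MeCN, 0 °C
Reagents that add atoms: bromoacetyl bromide, O=C(CBr)Br
Why: O-acylation of the secondary alcohol by the acid bromide under mild base gives the bromoacetate needed for diazo formation.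

Step 9
Reactants: 13 C4 bromoacetate
Product: 14 C4 diazoacetate
Conditions: TsNHNHTs, DBU, THF, 0 °C
Reagents that add atoms: N,N'-ditosylhydrazine, Cc1ccc(cc1)S(=O)(=O)NNS(=O)(=O)c1ccc(C)cc1
Why: N-alkylation of the ditosylhydrazine by the bromoacetate and DBU-induced double elimination of sulfinate is an established bromoacetate-to-diazoacetate conversion that leaves the benzyl ester untouched.

Step 10
Reactants: 14 C4 diazoacetate
Product: 15 tetracyclic cis-fused lactone (rings A to D; C8 unsubstituted; C13 benzyl ester; 3R,4S,10R,23R)
Conditions: Rh2(5S-MEPY)4 (1 mol %; dirhodium tetrakis[methyl (5S)-2-oxopyrrolidine-5-carboxylate], divalent rhodium), CH2Cl2, reflux, 14 added over 6 h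
Reagents that add atoms: none
Why: The divalent rhodium carboxamidate expels N2 from the diazoacetate and the electrophilic carbenoid carbon C8 inserts into a C10–H bond through a three-centre, hydride-transfer-like transition state with retention at carbon. The closest known reaction type is the dirhodium carboxamidate-catalysed insertion of 2-arylethyl and cycloalkyl diazoacetates into benzylic and ring C–H bonds to give β-substituted and cis-fused γ-butyrolactones. Ring D closes in the five-membered (1,5-insertion) mode, with O5–C6–C8 bridging C4 and C10. The new C10 centre is dictated by C4: with O5 pseudo-equatorial, the C10–H bond cis to O5 is pseudo-axial and aligned with the pyrrole π system, so C8 takes the place of that hydrogen and the lactone should be cis-fused (10R). The step needs site selectivity over the tertiary C3–H and the pseudo-equatorial C10–H (both also gauche to O5) and chemoselectivity over the pyrrole; the first rests on activation of the axial C10–H by the adjacent pyrrole, on the crowded position of C3–H between the ethyl group and C23 and on the strain of a trans-fused lactone, the second on the C13 benzyl ester and on the carboxamidate ligands, which temper the carbenoid and suppress aromatic addition.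

Step 11
Reactants: 15 tetracyclic cis-fused lactone
Product: 18 C8 α-methylene lactone, via Mannich base 16 (not isolated), via trimethylammonium iodide 17 (not isolated)
Conditions: LiN(SiMe3)2, THF, −78 °C; Me2N=CH2+ I−, −78 °C to rt; then MeI, MeOH, rt; then NaHCO3, CH2Cl2/H2O
Reagents that add atoms: N,N-dimethylmethyleneiminium iodide, C=[N+](C)C.[I-]
Why: The lithium enolate of lactone D undergoes Mannich aminomethylation at C8, and quaternisation followed by Hofmann-type β-elimination gives the exocyclic methylene, so no lasting stereocentre is created.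

Step 12
Reactants: 18 C8 α-methylene lactone
Product: 19 tetracyclic acid ((8R)-methyl lactone D, CO2H on C13)
Conditions: H2 (4 atm), 10% Pd/C, EtOAc, rt
Reagents that add atoms: none
Why: Heterogeneous hydrogenation should add H2 to the exocyclic alkene from the convex face of the cis-fused bicycle (the face of H4 and H10), which places the C8 methyl on the concave face (8R), while the same catalyst hydrogenolyses the benzyl ester to the acid.

Step 13
Reactants: 19 tetracyclic acid
Product: 21 C13 aldehyde, via decarboxylated pyrrole 20 (not isolated)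
Conditions: TFA, CH2Cl2, rt; then HC(OEt)3, 0 °C to rt; aq. NaHCO3
Reagents that add atoms: triethyl orthoformate, CCOC(OCC)OCC; water, O
Why: Acid-promoted ipso-protonation and decarboxylation of the pyrrole-2-carboxylic acid frees C13, which is then formylated by the diethoxycarbenium ion from the orthoformate (orthoformate formylation of α-free pyrroles), the acetal being hydrolysed on work-up.

Step 14
Reactants: 21 C13 aldehyde; 22 ethyl 2-(bromomethyl)acrylate
Product: 24 α-methylene bis-lactone, via silyl ether 23 (not isolated)
Conditions: CrCl2 (10 mol %), tridentate 1,8-bis(4-isopropyl-4,5-dihydrooxazol-2-yl)carbazole ligand (12 mol %, antipode giving Si-face addition), Mn powder, TMSCl, i-Pr2NEt, THF, rt; then TBAF, THF, −20 to 0 °C, pH 7 quench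
Reagents that add atoms: none
Why: In this catalytic enantioselective Nozaki–Hiyama–Kishi-type 2-(alkoxycarbonyl)allylation the allylchromium species formed from 22 should add to the Si face of the aldehyde under control of the chiral ligand to set C14 (S), and brief cold fluoride desilylation lets the alkoxide close onto the ethyl ester (5-exo-trig lactonisation) without acid, which spares the ionisable pyrrolyl carbinol.

Step 15
Reactants: 24 α-methylene bis-lactone
Product: 25 CNP0232452.6
Conditions: H2 (1 atm), 5% Rh/Al2O3, EtOAc, rt
Reagents that add atoms: none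
Why: Hydrogenation of the α-methylene-γ-butyrolactone from the face opposite the C14 pyrrolyl group should give the cis-2,4-disubstituted lactone (16S), and rhodium on alumina is chosen to avoid hydrogenolysis of the pyrrolic C14–O bond.

**Compound list**

1 | pyrrole | c1cc[nH]c1 | starting material
2 | ethyl 5-bromopentanoate | CCOC(=O)CCCCBr | starting material
3 | ethyl 5-(1H-pyrrol-1-yl)pentanoate | CCOC(=O)CCCCn1cccc1 | intermediate
4 | 5-(1H-pyrrol-1-yl)pentanoic acid | OC(=O)CCCCn1cccc1 | intermediate
5 | 5,6,7,8-tetrahydro-9H-pyrrolo[1,2-a]azepin-9-one | O=C1CCCCn2cccc12 | intermediate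
6 | racemic 6,7,8,9-tetrahydro-5H-pyrrolo[1,2-a]azepin-9-ol | OC1CCCCn2cccc12 | intermediate
7 | butanal | CCCC=O | starting material
8 | (2R)-2-[(9R)-6,7,8,9-tetrahydro-5H-pyrrolo[1,2-a]azepin-9-yl]butanal | CC[C@@H](C=O)[C@H]1CCCCn2cccc12 | intermediate
9 | (2S)-2-{(1R)-1-[(9R)-6,7,8,9-tetrahydro-5H-pyrrolo[1,2-a]azepin-9-yl]propyl}oxirane | CC[C@@H]([C@H]1CO1)[C@H]2CCCCn3cccc23 | intermediate
10 | tricyclic alcohol, rings A to C, (3R,4R,23R); C4–OH trans to the C3 ethyl, ethyl trans to C24 | CC[C@H]1[C@H](O)Cc2ccn3c2[C@@H]1CCCC3 | intermediate
11 | compound 10 carrying a trichloroacetyl group on C13 and an O-trichloroacetate on C4 | CC[C@H]1[C@H](OC(=O)C(Cl)(Cl)Cl)Cc2cc(C(=O)C(Cl)(Cl)Cl)n3c2[C@@H]1CCCC3 | intermediate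
12 | benzyl ester alcohol: compound 10 with CO2CH2Ph on C13, (3R,4R,23R) | CC[C@H]1[C@H](O)Cc2cc(C(=O)OCc4ccccc4)n3c2[C@@H]1CCCC3 | intermediate
13 | C4 bromoacetate of 12 | CC[C@H]1[C@H](OC(=O)CBr)Cc2cc(C(=O)OCc4ccccc4)n3c2[C@@H]1CCCC3 | intermediate
14 | C4 diazoacetate of 12 (precursor of the key step) | CC[C@H]1[C@H](OC(=O)C=[N+]=[N-])Cc2cc(C(=O)OCc4ccccc4)n3c2[C@@H]1CCCC3 | intermediate
15 | tetracyclic cis-fused lactone, rings A to D, C8 unsubstituted, C13 benzyl ester, (3R,4S,10R,23R) | CC[C@H]1[C@@H]2OC(=O)C[C@@H]2c2cc(C(=O)OCc4ccccc4)n3c2[C@@H]1CCCC3 | intermediate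
16 | compound 15 with a dimethylaminomethyl group on C8 (convex face) | CC[C@H]1[C@@H]2OC(=O)[C@@H](CN(C)C)[C@@H]2c2cc(C(=O)OCc4ccccc4)n3c2[C@@H]1CCCC3 | intermediate
17 | methiodide of 16 (trimethylammoniomethyl on C8, iodide) | CC[C@H]1[C@@H]2OC(=O)[C@@H](C[N+](C)(C)C)[C@@H]2c2cc(C(=O)OCc4ccccc4)n3c2[C@@H]1CCCC3.[I-] | intermediate
18 | compound 15 with an exocyclic methylene on C8 (ring stereocentres as in 15; the C10 descriptor becomes S by priority only) | CC[C@H]1[C@@H]2OC(=O)C(=C)[C@@H]2c2cc(C(=O)OCc4ccccc4)n3c2[C@@H]1CCCC3 | intermediate
19 | tetracyclic acid: lactone D with (8R)-methyl on the concave face, CO2H on C13, (3R,4S,8R,10R,23R) | CC[C@H]1[C@@H]2OC(=O)[C@H](C)[C@@H]2c2cc(C(=O)O)n3c2[C@@H]1CCCC3 | intermediate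
20 | compound 19 without the carboxyl group (C13–H) | CC[C@H]1[C@@H]2OC(=O)[C@H](C)[C@@H]2c2ccn3c2[C@@H]1CCCC3 | intermediate
21 | C13 aldehyde: compound 20 with CHO on C13 | CC[C@H]1[C@@H]2OC(=O)[C@H](C)[C@@H]2c2cc(C=O)n3c2[C@@H]1CCCC3 | intermediate
22 | ethyl 2-(bromomethyl)acrylate | C=C(CBr)C(=O)OCC | starting material
23 | (14S)-trimethylsilyl ether: C13 bears CH(OSiMe3)CH2C(=CH2)CO2Et | CC[C@H]1[C@@H]2OC(=O)[C@H](C)[C@@H]2c2cc([C@H](CC(=C)C(=O)OCC)O[Si](C)(C)C)n3c2[C@@H]1CCCC3 | intermediate
24 | α-methylene bis-lactone: target with C16=CH2 in place of C16-methyl, (14S) | CC[C@H]1[C@@H]2OC(=O)[C@H](C)[C@@H]2c2cc([C@@H]3CC(=C)C(=O)O3)n3c2[C@@H]1CCCC3 | intermediate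
25 | CNP0232452.6, (3R,4S,8R,10R,14S,16S,23R) in the numbering used here | CC[C@H]1[C@@H]2OC(=O)[C@H](C)[C@@H]2c2cc([C@@H]3C[C@H](C)C(=O)O3)n3c2[C@@H]1CCCC3 | target

**Step count**

Total: 15 steps. Longest linear sequence: 15 steps (from pyrrole; butanal and ethyl 2-(bromomethyl)acrylate enter as single reagents).

**Steps most likely to fail**

Step 10. The carbenoid may be diverted into the tertiary C3–H bond or the pseudo-equatorial C10–H bond (wrong ring fusion), or may add to the pyrrole π system, and a mismatch between the chiral catalyst and the chiral substrate can add to the loss of site selectivity. The fallback uses a stabilised acceptor/acceptor carbenoid and sets out from alcohol 12. Esterification with mono-tert-butyl malonate (DCC, DMAP, CH2Cl2) gives the mixed tert-butyl malonate F1. Diazo transfer (4-acetamidobenzenesulfonyl azide, Et3N, MeCN) gives the diazomalonate F2. Rh2(OAc)4 (dirhodium tetraacetate, divalent rhodium) in refluxing benzene should then give the C8 tert-butoxycarbonyl lactone F3, because the bulkier malonate carbenoid is expected to discriminate more sharply in favour of the activated, less hindered C10–H bond. TFA cleaves the tert-butyl ester and warming in toluene decarboxylates the malonic half-acid, which returns the route to lactone 15.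

Step 4. The enamine may discriminate poorly between the two faces of the azafulvenium ion (erosion at C23), the cation may lose a proton to a vinylpyrrole, or the carbinol may self-condense. The fallback is an auxiliary-controlled SN1 alkylation and sets out from carbinol 6. The chlorotitanium enolate of (S)-4-benzyl-3-butanoyloxazolidin-2-one (TiCl4, i-Pr2NEt, CH2Cl2, −78 °C), with a second equivalent of TiCl4 to ionise 6, should give the N-acyl oxazolidinone F4. In F4 C3 is fixed by the auxiliary, and the C23 epimers are stable diastereomers that can be separated by crystallisation or chromatography. LiBH4 in wet THF releases the auxiliary and gives the primary alcohol F5, and Parikh–Doering oxidation (SO3·pyridine, DMSO, Et3N) returns the route to aldehyde 8.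

Step 5. Facial selectivity in the ylide addition may be weak, or the basic ylide may epimerise C3; either gives the wrong relative configuration at C4, which would then be relayed to C10. The fallback sets C4 on the ring and sets out from alcohol 10 as step 6 delivers it, together with its C4 epimer. Parikh–Doering oxidation (SO3·pyridine, DMSO, Et3N) converges both epimers on the tricyclic C4 ketone F6, in which the C3 ethyl group can settle in the trans, pseudo-equatorial position. NaBH4 in MeOH at −40 °C should then deliver hydride axially and give the equatorial alcohol trans to the ethyl group, which is compound 10 again.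

Further compounds
F1 | step 10 | mixed tert-butyl malonate of alcohol 12 at O5 | CC[C@H]1[C@H](OC(=O)CC(=O)OC(C)(C)C)Cc2cc(C(=O)OCc4ccccc4)n3c2[C@@H]1CCCC3
F2 | step 10 | diazomalonate derived from F1 | CC[C@H]1[C@H](OC(=O)C(=[N+]=[N-])C(=O)OC(C)(C)C)Cc2cc(C(=O)OCc4ccccc4)n3c2[C@@H]1CCCC3
F3 | step 10 | lactone 15 bearing a tert-butoxycarbonyl group on C8 (C8 epimers, configuration immaterial) | CC[C@H]1[C@@H]2OC(=O)C(C(=O)OC(C)(C)C)[C@@H]2c2cc(C(=O)OCc4ccccc4)n3c2[C@@H]1CCCC3
F4 | step 4 | (4S)-4-benzyl-3-{(2R)-2-[(9R)-6,7,8,9-tetrahydro-5H-pyrrolo[1,2-a]azepin-9-yl]butanoyl}oxazolidin-2-one | CC[C@@H](C(=O)N1[C@@H](Cc2ccccc2)COC1=O)[C@H]3CCCCn4cccc34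
F5 | step 4 | (2R)-2-[(9R)-6,7,8,9-tetrahydro-5H-pyrrolo[1,2-a]azepin-9-yl]butan-1-ol | CC[C@@H](CO)[C@H]1CCCCn2cccc12
F6 | step 5 | tricyclic C4 ketone (rings A to C, 3R,23R) | CC[C@H]1C(=O)Cc2ccn3c2[C@@H]1CCCC3
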